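**Plan**

- Retrosynthesis cuts the C5–C(alkenyl) bond of the propenal chain, then the O1–C2 ether bond of the dihydrofuran ring, then the C2–C3 bond, and last the bond from C3 to its hydroxymethyl carbon.
- Forward, the formyl carbon of O-allylated 5-bromo-o-vanillin becomes C3: one-carbon homologation gives the arylacetic acid, its oxazolidinone imide is joined to veratraldehyde by an aldol reaction (C2–C3), and reduction turns the acyl carbon into the hydroxymethyl group.
- After release of the ring A phenol, the only ring made in the route, the dihydrofuran, closes through O1–C2; the enal chain is attached at C5 last by a Heck reaction.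
- The closure rests on one feature: C2 bears the 3,4-dimethoxyphenyl ring, whose para-methoxy group stabilises a C2 cation, and C2 is also the carbon that the ring oxygen O1 must bond to, so the C2 configuration is disposable and is rebuilt under the sole control of C3.
- Stereochemistry: C3 (S) comes from the (R)-4-benzyloxazolidinone auxiliary in the aldol step, C2 (R) from ring closure trans to C3, and the E alkene from the Heck reaction.

Key step: step 8

Remark: the carbinol configuration made in step 5 is immaterial because step 8 passes through a planar cation, and the primary hydroxyl is carried unprotected through the ring closure; O1, C2, C3, C5 and C7 are positions of the 2,3-dihydrobenzofuran of the target.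

**Route**

Step 1
Reactants: 1 5-bromo-2-hydroxy-3-methoxybenzaldehyde
Product: 2 2-(allyloxy)-5-bromo-3-methoxybenzaldehyde
Conditions: allyl bromide, K2CO3, DMF, rt
Reagents that add atoms: allyl bromide, C=CCBr
Why: Williamson ether synthesis: the phenol, made more acidic by the ortho formyl group, is O-alkylated by the allylic bromide under mild carbonate base, and the allyl ether is chosen because it tolerates ylide, aqueous acid, chlorite, boron triflate and borohydride and can later be removed without hydrogenolysis of the aryl bromide.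

Step 2
Reactants: 2 2-(allyloxy)-5-bromo-3-methoxybenzaldehyde
Product: 3 2-(allyloxy)-5-bromo-1-methoxy-3-(2-methoxyethenyl)benzene (E/Z mixture)
Conditions: MeOCH2PPh3Cl, KOtBu, THF, 0 °C to rt
Reagents that add atoms: (methoxymethyl)triphenylphosphonium chloride, COC[P+](c1ccccc1)(c1ccccc1)c1ccccc1.[Cl-]
Why: Wittig olefination with the non-stabilised methoxymethylene ylide adds the one carbon that becomes the hydroxymethyl carbon of the target and gives an enol ether whose E/Z composition is irrelevant, since both isomers hydrolyse to the same aldehyde.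

Step 3
Reactants: 3 2-(allyloxy)-5-bromo-1-methoxy-3-(2-methoxyethenyl)benzene (E/Z mixture)
Product: 5 2-[2-(allyloxy)-5-bromo-3-methoxyphenyl]acetic acid, via arylacetaldehyde 4 (not isolated)
Conditions: 2 M HCl, THF, 50 °C; then NaClO2, NaH2PO4, 2-methyl-2-butene, t-BuOH/H2O, 0 °C to rt
Reagents that add atoms: water, O; sodium chlorite NaClO2, [Na+].[O-]Cl=O
Why: Acid-catalysed enol ether hydrolysis followed by Pinnick oxidation: protonation at the benzylic carbon and hydration release the arylacetaldehyde, which is taken crude into the buffered chlorite oxidation so that the enolisable aldehyde is never stored, while 2-methyl-2-butene intercepts hypochlorous acid and protects the allyl group and the electron-rich ring.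

Step 4
Reactants: 5 2-[2-(allyloxy)-5-bromo-3-methoxyphenyl]acetic acid; 6 (4R)-4-benzyl-1,3-oxazolidin-2-one
Product: 8 (4R)-3-{2-[2-(allyloxy)-5-bromo-3-methoxyphenyl]acetyl}-4-benzyl-1,3-oxazolidin-2-one, via mixed pivalic anhydride 7 (not isolated)
Conditions: PivCl, Et3N, THF, −20 °C; then 6, LiCl, −20 °C to rt
Reagents that add atoms: none
Why: N-Acylation of the oxazolidinone through a mixed pivalic anhydride: under LiCl and Et3N the carbamate nitrogen attacks the less hindered arylacetyl carbonyl, which avoids a strong base that could deprotonate the acidic benzylic methylene.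

Step 5
Reactants: 8 (4R)-3-{2-[2-(allyloxy)-5-bromo-3-methoxyphenyl]acetyl}-4-benzyl-1,3-oxazolidin-2-one; 9 3,4-dimethoxybenzaldehyde
Product: 12 (4R)-3-[(2R,3R)-2-[2-(allyloxy)-5-bromo-3-methoxyphenyl]-3-(3,4-dimethoxyphenyl)-3-hydroxypropanoyl]-4-benzyl-1,3-oxazolidin-2-one, via Z dibutylboron enolate 10 (not isolated), via dibutylboron aldolate 11 (not isolated)
Conditions: Bu2BOTf, iPr2NEt, CH2Cl2, −78 to 0 °C; then 9, −78 to 0 °C; then pH 7 phosphate buffer, MeOH, 30% H2O2, 0 °C
Reagents that add atoms: none
Why: Evans syn-aldol reaction: soft enolisation gives the Z boron enolate, which adds to the aldehyde through a closed chair transition state from the enolate face remote from the benzyl group of the auxiliary (imide carbonyls opposed), so the alpha carbon, the future C3, is set as R in the imide with the carbinol syn to it.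

Step 6
Reactants: 12 (4R)-3-[(2R,3R)-2-[2-(allyloxy)-5-bromo-3-methoxyphenyl]-3-(3,4-dimethoxyphenyl)-3-hydroxypropanoyl]-4-benzyl-1,3-oxazolidin-2-one
Product: 13 (1R,2S)-2-[2-(allyloxy)-5-bromo-3-methoxyphenyl]-1-(3,4-dimethoxyphenyl)propane-1,3-diol
Conditions: LiBH4, MeOH (1 equiv), THF, 0 °C
Reagents that add atoms: none
Why: Reductive removal of the Evans auxiliary with LiBH4: hydride attacks the exocyclic imide carbonyl, the acyl carbon is taken down to the primary alcohol under conditions too mild for retro-aldol cleavage or epimerisation of the benzylic stereocentre, and the oxazolidinone is released for reuse.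

Step 7
Reactants: 13 (1R,2S)-2-[2-(allyloxy)-5-bromo-3-methoxyphenyl]-1-(3,4-dimethoxyphenyl)propane-1,3-diol
Product: 14 (1R,2S)-2-(5-bromo-2-hydroxy-3-methoxyphenyl)-1-(3,4-dimethoxyphenyl)propane-1,3-diol
Conditions: Pd(PPh3)4 (5 mol %), morpholine, THF, rt
Reagents that add atoms: none
Why: Palladium-catalysed deallylation of the Tsuji–Trost type: zerovalent palladium ionises the aryl allyl ether to a pi-allyl complex that morpholine captures irreversibly, freeing the phenol under neutral conditions at a temperature where oxidative addition into the electron-rich aryl bromide should not compete and the ionisable benzylic alcohol is left alone.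

Step 8
Reactants: 14 (1R,2S)-2-(5-bromo-2-hydroxy-3-methoxyphenyl)-1-(3,4-dimethoxyphenyl)propane-1,3-diol
Product: 15 [(2R,3S)-5-bromo-2-(3,4-dimethoxyphenyl)-7-methoxy-2,3-dihydro-1-benzofuran-3-yl]methanol
Conditions: TsOH·H2O (10 mol %), CH2Cl2, 0 °C to rt
Reagents that add atoms: none
Why: The sulfonic acid protonates the benzylic hydroxyl of 14, water leaves, and the carbocation at the future C2, shared with the para-methoxy oxygen of the dimethoxyphenyl ring in the manner of an O-methylated para-quinone methide, is captured by the ring A phenol oxygen to form the O1–C2 bond. The closest known reaction type is the acid-mediated cyclodehydration (SN1 etherification) of 1-aryl-2-(2-hydroxyaryl)propane-1,3-diols to trans-2-aryl-2,3-dihydrobenzofurans, which is known to proceed with the primary hydroxyl free. The single ring formed, the five-membered dihydrofuran, closes in the 5-exo-trig mode, the oxygen adding to a planar cationic carbon whose pi bonding lies outside the new ring. The one new stereocentre, C2, is controlled only by the C3 stereocentre: the oxygen adds to the face opposite the hydroxymethyl group, and because the benzylic ether can reionise under the same acid, any cis isomer and either carbinol epimer should drain into the more stable trans ring, which gives 2R from 3S. The step needs trans diastereoselectivity and selectivity for the phenol over the primary hydroxyl; the former is secured by the C3 substituent as described, the latter by ring size, since the primary oxygen could only close a strained four-membered ether, while catalytic acid at or below room temperature is meant to keep proton loss from C3 and loss of formaldehyde from the cation in the background.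

Step 9
Reactants: 15 [(2R,3S)-5-bromo-2-(3,4-dimethoxyphenyl)-7-methoxy-2,3-dihydro-1-benzofuran-3-yl]methanol
Product: 17 4-O-methylbalanophonin = (2E)-3-[(2R,3S)-2-(3,4-dimethoxyphenyl)-3-(hydroxymethyl)-7-methoxy-2,3-dihydro-1-benzofuran-5-yl]prop-2-enal, via cinnamaldehyde diethyl acetal 16 (not isolated)
Conditions: acrolein diethyl acetal, Pd(OAc)2 (3 mol %), nBu4NOAc, K2CO3, KCl, DMF, 90 °C; then 2 M HCl, rt
Reagents that add atoms: acrolein diethyl acetal, C=CC(OCC)OCC; water, O
Why: Heck reaction under phosphine-free conditions with tetrabutylammonium acetate: oxidative addition into the C5–Br bond, syn insertion of the terminal alkene and syn beta-hydride elimination from the benzylic carbon give the E cinnamyl acetal, and brief aqueous acid then unmasks the enal while the primary alcohol, the aryl ethers and both stereocentres, which carry no acidic hydrogen, are untouched.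

**Compound list**

1 | 5-bromo-2-hydroxy-3-methoxybenzaldehyde (5-bromo-o-vanillin) | O=Cc1cc(Br)cc(OC)c1O | starting material
2 | 2-(allyloxy)-5-bromo-3-methoxybenzaldehyde | O=Cc1cc(Br)cc(OC)c1OCC=C | intermediate
3 | 2-(allyloxy)-5-bromo-1-methoxy-3-(2-methoxyethenyl)benzene, E/Z mixture | COC=Cc1cc(Br)cc(OC)c1OCC=C | intermediate
4 | 2-[2-(allyloxy)-5-bromo-3-methoxyphenyl]acetaldehyde | O=CCc1cc(Br)cc(OC)c1OCC=C | intermediate (not isolated)
5 | 2-[2-(allyloxy)-5-bromo-3-methoxyphenyl]acetic acid | OC(=O)Cc1cc(Br)cc(OC)c1OCC=C | intermediate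
6 | (4R)-4-benzyl-1,3-oxazolidin-2-one | O=C1N[C@H](Cc2ccccc2)CO1 | starting material
7 | 2-[2-(allyloxy)-5-bromo-3-methoxyphenyl]acetic pivalic anhydride | CC(C)(C)C(=O)OC(=O)Cc1cc(Br)cc(OC)c1OCC=C | intermediate (not isolated)
8 | (4R)-3-{2-[2-(allyloxy)-5-bromo-3-methoxyphenyl]acetyl}-4-benzyl-1,3-oxazolidin-2-one | O=C(Cc1cc(Br)cc(OC)c1OCC=C)N1[C@H](Cc2ccccc2)COC1=O | intermediate
9 | 3,4-dimethoxybenzaldehyde (veratraldehyde) | COc1ccc(C=O)cc1OC | starting material
10 | (4R)-3-{(Z)-2-[2-(allyloxy)-5-bromo-3-methoxyphenyl]-1-[(dibutylboranyl)oxy]ethenyl}-4-benzyl-1,3-oxazolidin-2-one | CCCCB(CCCC)O/C(N1[C@H](Cc2ccccc2)COC1=O)=C\c1cc(Br)cc(OC)c1OCC=C | intermediate (not isolated)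
11 | O-dibutylboranyl derivative of 12 (boron aldolate) | O=C(N1[C@H](Cc2ccccc2)COC1=O)[C@H](c1cc(Br)cc(OC)c1OCC=C)[C@@H](OB(CCCC)CCCC)c1ccc(OC)c(OC)c1 | intermediate (not isolated)
12 | (4R)-3-[(2R,3R)-2-[2-(allyloxy)-5-bromo-3-methoxyphenyl]-3-(3,4-dimethoxyphenyl)-3-hydroxypropanoyl]-4-benzyl-1,3-oxazolidin-2-one | O=C(N1[C@H](Cc2ccccc2)COC1=O)[C@H](c1cc(Br)cc(OC)c1OCC=C)[C@@H](O)c1ccc(OC)c(OC)c1 | intermediate
13 | (1R,2S)-2-[2-(allyloxy)-5-bromo-3-methoxyphenyl]-1-(3,4-dimethoxyphenyl)propane-1,3-diol | OC[C@H](c1cc(Br)cc(OC)c1OCC=C)[C@@H](O)c1ccc(OC)c(OC)c1 | intermediate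
14 | (1R,2S)-2-(5-bromo-2-hydroxy-3-methoxyphenyl)-1-(3,4-dimethoxyphenyl)propane-1,3-diol | OC[C@H](c1cc(Br)cc(OC)c1O)[C@@H](O)c1ccc(OC)c(OC)c1 | intermediate
15 | [(2R,3S)-5-bromo-2-(3,4-dimethoxyphenyl)-7-methoxy-2,3-dihydro-1-benzofuran-3-yl]methanol | COc1ccc([C@@H]2Oc3c(OC)cc(Br)cc3[C@H]2CO)cc1OC | intermediate
16 | [(2R,3S)-5-[(1E)-3,3-diethoxyprop-1-en-1-yl]-2-(3,4-dimethoxyphenyl)-7-methoxy-2,3-dihydro-1-benzofuran-3-yl]methanol | COc1ccc([C@@H]2Oc3c(OC)cc(/C=C/C(OCC)OCC)cc3[C@H]2CO)cc1OC | intermediate (not isolated)
17 | 4-O-methylbalanophonin, (2E)-3-[(2R,3S)-2-(3,4-dimethoxyphenyl)-3-(hydroxymethyl)-7-methoxy-2,3-dihydro-1-benzofuran-5-yl]prop-2-enal | COc1ccc([C@@H]2Oc3c(OC)cc(/C=C/C=O)cc3[C@H]2CO)cc1OC | target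

**Step count and risks**

Total step count: 9 steps. Longest linear sequence: 9 steps (1 to 17); compounds 6 and 9 are purchased and enter in steps 4 and 5.

Steps most likely to fail:

Step 5. The boron aldolate, flanked by two aryl groups, may revert to enolate and aldehyde before or during the oxidative work-up, and the ortho-allyloxy ring may weaken the facial bias; either would lower the configurational purity of the carbon that becomes C3. The fallback changes auxiliary and metal. Setting out from acid 5, coupling with (R)-4-benzyl-1,3-thiazolidine-2-thione (EDC·HCl, DMAP, CH2Cl2) would give (4R)-3-{2-[2-(allyloxy)-5-bromo-3-methoxyphenyl]acetyl}-4-benzyl-1,3-thiazolidine-2-thione F1. Its chlorotitanium enolate (TiCl4, iPr2NEt, N-methyl-2-pyrrolidinone, CH2Cl2, −78 °C), formed with the added amide keeping the thiocarbonyl off titanium so that the same enolate face reacts, should add to veratraldehyde 9 to give the syn-aldol adduct (4R)-3-[(2R,3R)-2-[2-(allyloxy)-5-bromo-3-methoxyphenyl]-3-(3,4-dimethoxyphenyl)-3-hydroxypropanoyl]-4-benzyl-1,3-thiazolidine-2-thione F2. The thioimide is cleaved by NaBH4 in THF/H2O far more readily than the imide, and the route is rejoined at diol 13.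

Step 8. The cation may shed formaldehyde through the free primary hydroxyl, be captured by that hydroxyl of a second molecule, or close with an insufficient trans bias next to the small hydroxymethyl group. The fallback masks the primary alcohol before ionisation. Setting out from diol 13, TBSCl and imidazole in CH2Cl2 at 0 °C should silylate the primary hydroxyl selectively to give (1R,2S)-2-[2-(allyloxy)-5-bromo-3-methoxyphenyl]-3-[(tert-butyldimethylsilyl)oxy]-1-(3,4-dimethoxyphenyl)propan-1-ol F3. Deallylation as in step 7 would give (1R,2S)-2-(5-bromo-2-hydroxy-3-methoxyphenyl)-3-[(tert-butyldimethylsilyl)oxy]-1-(3,4-dimethoxyphenyl)propan-1-ol F4. Catalytic camphorsulfonic acid in dry CH2Cl2 should close the ring to tert-butyl{[(2R,3S)-5-bromo-2-(3,4-dimethoxyphenyl)-7-methoxy-2,3-dihydro-1-benzofuran-3-yl]methoxy}dimethylsilane F5, in which the bulkier silyloxymethyl group reinforces the trans preference and fragmentation is shut off. Bu4NF in THF then removes the silyl group and the route is rejoined at 15.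

Step 9. Oxidative addition into the electron-rich C5–Br bond may be slow without a phosphine, and beta-hydride elimination towards the acetal carbon would divert material to a saturated ester instead of the enal. The fallback replaces the Heck reaction by a Suzuki–Miyaura coupling that brings the E double bond ready-made. Setting out from bromide 15, commercial (E)-2-(3,3-diethoxyprop-1-en-1-yl)-4,4,5,5-tetramethyl-1,3,2-dioxaborolane, Pd(dppf)Cl2 and K2CO3 in dioxane/H2O at 80 °C should give acetal 16, where the route is rejoined, and the acidic work-up of step 9 then gives 17. This fallback makes no compound outside the list (F0).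

Further compounds
F1 | step 5 | (4R)-3-{2-[2-(allyloxy)-5-bromo-3-methoxyphenyl]acetyl}-4-benzyl-1,3-thiazolidine-2-thione | O=C(Cc1cc(Br)cc(OC)c1OCC=C)N1[C@H](Cc2ccccc2)CSC1=S
F2 | step 5 | (4R)-3-[(2R,3R)-2-[2-(allyloxy)-5-bromo-3-methoxyphenyl]-3-(3,4-dimethoxyphenyl)-3-hydroxypropanoyl]-4-benzyl-1,3-thiazolidine-2-thione | O=C(N1[C@H](Cc2ccccc2)CSC1=S)[C@H](c1cc(Br)cc(OC)c1OCC=C)[C@@H](O)c1ccc(OC)c(OC)c1
F3 | step 8 | (1R,2S)-2-[2-(allyloxy)-5-bromo-3-methoxyphenyl]-3-[(tert-butyldimethylsilyl)oxy]-1-(3,4-dimethoxyphenyl)propan-1-ol | CC(C)(C)[Si](C)(C)OC[C@H](c1cc(Br)cc(OC)c1OCC=C)[C@@H](O)c1ccc(OC)c(OC)c1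
F4 | step 8 | (1R,2S)-2-(5-bromo-2-hydroxy-3-methoxyphenyl)-3-[(tert-butyldimethylsilyl)oxy]-1-(3,4-dimethoxyphenyl)propan-1-ol | CC(C)(C)[Si](C)(C)OC[C@H](c1cc(Br)cc(OC)c1O)[C@@H](O)c1ccc(OC)c(OC)c1
F5 | step 8 | tert-butyl{[(2R,3S)-5-bromo-2-(3,4-dimethoxyphenyl)-7-methoxy-2,3-dihydro-1-benzofuran-3-yl]methoxy}dimethylsilane | COc1ccc([C@@H]2Oc3c(OC)cc(Br)cc3[C@H]2CO[Si](C)(C)C(C)(C)C)cc1OC
F0 | step 9 | none | none
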